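Everything rests on building ring A instead of buying it. It is cut at C5–C6, C4a–C8a and C8–C8a into an alkyne, an alkoxycarbene and carbon monoxide. The feature exploited is the para relation of the oxygens on C6 and C8a of ring A, with the C7 methoxy group next to C6, which is the hydroquinone monoether pattern of a Dötz benzannulation. In one operation a benzyloxy(1-methoxyvinyl)carbene chromium complex, one of its carbonyl ligands and a terminal ynone that already holds C2, C3, C4 and ring B give the ortho-acylphenol with O6 benzylated and O7 methylated. Loss of methanol then closes ring C, and hydrogenolysis frees the C6 hydroxyl.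

Key step: step 7

Assumption: compounds 11–18 are drawn as the E enol ethers expected from step 3. The geometry has no bearing on the outcome, because this double bond becomes C2=C3 of the pyranone in step 8.
Remark on notation: in the SMILES, carbonyl ligands of the σ-bonded chromium complexes are written as Cr=C=O. Those of Cr(CO)6 and of the η6 complex 17 are written as separate fragments.

Step 1
Reactants: 1 methyl vinyl ether; 2 chromium hexacarbonyl, Cr(CO)6
Product: 5 tetramethylammonium pentacarbonyl(2-methoxyprop-2-enoyl)chromate, via 1-methoxyvinyllithium 3 (not isolated), via lithium acylchromate 4 (not isolated)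
Conditions: t-BuLi, THF, −78 → 0 °C; Cr(CO)6, Et2O, 0 °C → rt; Me4NBr, degassed H2O, rt, extraction into CH2Cl2
Reagents that add atoms: tetramethylammonium bromide C[N+](C)(C)C.[Br-]; tert-butyllithium [Li]C(C)(C)C (lithium held only in 3 and 4)
Why: First half of the Fischer carbene synthesis: t-BuLi removes the α-vinyl proton of the enol ether, the vinyllithium adds to a carbonyl ligand of Cr(CO)6, and cation exchange turns the lithium acylchromate into an ammonium salt that can be dried, stored and dissolved in CH2Cl2.

Step 2
Reactants: 5 tetramethylammonium pentacarbonyl(2-methoxyprop-2-enoyl)chromate; 6 benzyl alcohol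
Product: 8 pentacarbonyl[(benzyloxy)(1-methoxyvinyl)carbene]chromium, via acetoxycarbene complex 7 (not isolated)
Conditions: AcBr (1.05 equiv), CH2Cl2, −40 °C; then BnOH (1.2 equiv), −40 → −10 °C; quick silica filtration under Ar
Reagents that add atoms: acetyl bromide CC(=O)Br (acetyl group held only in 7)
Why: Second half of the Fischer carbene synthesis in its acyl-activation variant: O-acetylation gives a very electrophilic acyloxycarbene, and benzyl alcohol displaces acetate at the carbene carbon by addition–elimination, which at −40 °C should be much faster than conjugate addition to the vinyl CH2.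

Step 3
Reactants: 9 methyl 3,4,5-trimethoxyphenylacetate
Product: 11 methyl (E)-3-methoxy-2-(3,4,5-trimethoxyphenyl)acrylate, via sodium enolate 10 (not isolated)
Conditions: NaH, HCO2Me, THF–DMF (4:1), 0 °C → rt; then Me2SO4, rt
Reagents that add atoms: methyl formate COC=O; dimethyl sulfate COS(=O)(=O)OC; sodium hydride [Na+].[H-] (sodium held only in 10)
Why: Crossed Claisen condensation with the non-enolisable formate followed by O-alkylation of the delocalised enolate with a hard methylating agent, the standard entry to β-methoxyacrylates, which should favour the E isomer with the methoxy group anti to the ester.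

Step 4
Reactants: 11 methyl (E)-3-methoxy-2-(3,4,5-trimethoxyphenyl)acrylate
Product: 12 (E)-3-methoxy-2-(3,4,5-trimethoxyphenyl)acrylic acid
Conditions: LiOH·H2O, THF–MeOH–H2O, 50 °C; then cold 1 M HCl to pH 3, 0 °C
Reagents that add atoms: lithium hydroxide [Li+].[OH-]
Why: Ordinary saponification, well known for β-alkoxyacrylates: attack of methoxide at the β-carbon is degenerate, and brief cold acidification leaves the vinylogous carbonate intact.

Step 5
Reactants: 12 (E)-3-methoxy-2-(3,4,5-trimethoxyphenyl)acrylic acid
Product: 14 (E)-N,3-dimethoxy-N-methyl-2-(3,4,5-trimethoxyphenyl)acrylamide, via acyl imidazolide 13 (not isolated)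
Conditions: CDI (1.2 equiv), CH2Cl2, rt; then MeNH(OMe)·HCl (1.5 equiv), rt
Reagents that add atoms: N,O-dimethylhydroxylamine hydrochloride CNOC.Cl; 1,1'-carbonyldiimidazole O=C(n1ccnc1)n1ccnc1 (imidazolyl group held only in 13)
Why: Amide coupling through the acyl imidazolide: the weakly basic amine meets an activated acyl carbon instead of a metal amide meeting the sluggish ester 11, so displacement of the β-methoxy group, the danger of a direct aminolysis, is avoided.

Step 6
Reactants: 14 (E)-N,3-dimethoxy-N-methyl-2-(3,4,5-trimethoxyphenyl)acrylamide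
Product: 16 (E)-1-methoxy-2-(3,4,5-trimethoxyphenyl)pent-1-en-4-yn-3-one, via magnesium hemiaminal chelate 15 (not isolated)
Conditions: HC≡CMgBr (3 equiv), THF, 0 °C → rt; inverse quench into cold 1 M HCl–Et2O, 0 °C
Reagents that add atoms: ethynylmagnesium bromide C#C[Mg]Br
Why: Weinreb ketone synthesis: the magnesium chelate 15 holds until the quench and so stops a second addition, alkynyl Grignard reagents add 1,2 rather than 1,4, and pouring into cold acid protonates the released amine before it can add to the terminal ynone.

Step 7
Reactants: 8 pentacarbonyl[(benzyloxy)(1-methoxyvinyl)carbene]chromium; 16 (E)-1-methoxy-2-(3,4,5-trimethoxyphenyl)pent-1-en-4-yn-3-one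
Product: 18 (E)-1-[5-(benzyloxy)-2-hydroxy-4-methoxyphenyl]-3-methoxy-2-(3,4,5-trimethoxyphenyl)prop-2-en-1-one, via tricarbonylchromium arene complex 17 (not isolated)
Conditions: 8 (1.3 equiv), 16 (1.0 equiv), degassed THF (0.1 M), Ar, 50 °C; then air, Et2O, daylight, rt, filtration through Celite
Reagents that add atoms: none
Why: Thermal loss of a cis carbonyl ligand from 8 opens a site for the alkyne of 16, which inserts into the Cr=C bond with its CH terminus bonded to the carbene carbon (C5–C6); the new chromium vinylcarbene takes up a carbonyl ligand to give a chromium-bound dienylketene (C4a–C8a), and this closes and tautomerises to the phenol, held at first as the Cr(CO)3 complex 17 that air then strips without touching the hydroquinone monoether. The closest known reaction type is the Dötz benzannulation of alkenyl(alkoxy)carbene chromium complexes with terminal alkynes, in which α-alkoxyvinyl carbenes and acyl alkynes have each served as partners, so only their combination is new here. Ring A closes by a 6π electrocyclisation of the dienylketene that forms C8–C8a between the vinyl CH2 and the ketene carbon, followed by enolisation of the cyclohexadienone. No stereocentre is created, and the enol ether geometry of 16 is not involved. Two selectivities are needed: the direction of insertion, secured because the terminal alkyne puts its only substituent, the acyl group, away from the carbene carbon and hence next to the CO-derived C8a, and phenol formation rather than cyclopentannulation, furan or lactone formation, which is favoured by an alkenyl rather than aryl carbene, by chromium, by the alkoxy donor and by an ether solvent at moderate temperature. Because the benzyl group on O6 and the methyl group on O7 enter with different building blocks, the two adjacent oxygens never have to be told apart later.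

Step 8
Reactants: 18 (E)-1-[5-(benzyloxy)-2-hydroxy-4-methoxyphenyl]-3-methoxy-2-(3,4,5-trimethoxyphenyl)prop-2-en-1-one
Product: 19 6-(benzyloxy)-7-methoxy-3-(3,4,5-trimethoxyphenyl)-4H-chromen-4-one
Conditions: p-TsOH·H2O (10 mol %), MeOH–THF, 60 °C
Reagents that add atoms: none
Why: Acid-catalysed addition–elimination (6-endo oxa-Michael addition of the C8a hydroxyl to C2, then loss of methanol), the same closure that ends the classical deoxybenzoin route to isoflavones, driven by formation of the aromatic 4-pyranone, so that any 19 formed already in step 7 is simply carried along.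

Step 9
Reactants: 19 6-(benzyloxy)-7-methoxy-3-(3,4,5-trimethoxyphenyl)-4H-chromen-4-one
Product: 20 6-hydroxy-7-methoxy-3-(3,4,5-trimethoxyphenyl)-4H-chromen-4-one (CNP0248931.0)
Conditions: H2 (1 atm), 10% Pd/C, EtOAc–THF, rt, stopped when 19 is consumed
Reagents that add atoms: none
Why: Catalytic hydrogenolysis of an aryl benzyl ether, which at 1 atm in a neutral solvent is faster than saturation of the C2=C3 bond and leaves the four aryl methyl ethers untouched.

Compound list
1 | methyl vinyl ether | C=COC | starting material
2 | chromium hexacarbonyl, Cr(CO)6 | [C-]#[O+].[C-]#[O+].[C-]#[O+].[C-]#[O+].[C-]#[O+].[C-]#[O+].[Cr] | starting material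
3 | 1-methoxyvinyllithium | [Li]C(=C)OC | intermediate
4 | lithium pentacarbonyl(2-methoxyprop-2-enoyl)chromate | C=C(OC)C([O-])=[Cr](=C=O)(=C=O)(=C=O)(=C=O)=C=O.[Li+] | intermediate
5 | tetramethylammonium pentacarbonyl(2-methoxyprop-2-enoyl)chromate | C=C(OC)C([O-])=[Cr](=C=O)(=C=O)(=C=O)(=C=O)=C=O.C[N+](C)(C)C | intermediate
6 | benzyl alcohol | OCc1ccccc1 | starting material
7 | pentacarbonyl[(acetoxy)(1-methoxyvinyl)carbene]chromium | C=C(OC)C(OC(C)=O)=[Cr](=C=O)(=C=O)(=C=O)(=C=O)=C=O | intermediate
8 | pentacarbonyl[(benzyloxy)(1-methoxyvinyl)carbene]chromium | C=C(OC)C(OCc1ccccc1)=[Cr](=C=O)(=C=O)(=C=O)(=C=O)=C=O | intermediate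
9 | methyl 3,4,5-trimethoxyphenylacetate | COC(=O)Cc1cc(OC)c(OC)c(OC)c1 | starting material
10 | sodium enolate of methyl 3-oxo-2-(3,4,5-trimethoxyphenyl)propanoate | COC(=O)C(=C[O-])c1cc(OC)c(OC)c(OC)c1.[Na+] | intermediate
11 | methyl (E)-3-methoxy-2-(3,4,5-trimethoxyphenyl)acrylate | CO/C=C(/C(=O)OC)c1cc(OC)c(OC)c(OC)c1 | intermediate
12 | (E)-3-methoxy-2-(3,4,5-trimethoxyphenyl)acrylic acid | CO/C=C(/C(=O)O)c1cc(OC)c(OC)c(OC)c1 | intermediate
13 | (E)-1-(1H-imidazol-1-yl)-3-methoxy-2-(3,4,5-trimethoxyphenyl)prop-2-en-1-one | CO/C=C(/C(=O)n1ccnc1)c1cc(OC)c(OC)c(OC)c1 | intermediate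
14 | (E)-N,3-dimethoxy-N-methyl-2-(3,4,5-trimethoxyphenyl)acrylamide | CO/C=C(/C(=O)N(C)OC)c1cc(OC)c(OC)c(OC)c1 | intermediate
15 | bromomagnesium alkoxide of the tetrahedral ethynyl adduct of 14 (racemic at the carbinol carbon) | CO/C=C(/C(O[Mg]Br)(C#C)N(C)OC)c1cc(OC)c(OC)c(OC)c1 | intermediate
16 | (E)-1-methoxy-2-(3,4,5-trimethoxyphenyl)pent-1-en-4-yn-3-one | CO/C=C(/C(=O)C#C)c1cc(OC)c(OC)c(OC)c1 | intermediate
17 | tricarbonyl(η6-arene)chromium complex of 18, chromium on ring A | CO/C=C(/C(=O)c1cc(OCc2ccccc2)c(OC)cc1O)c1cc(OC)c(OC)c(OC)c1.[Cr].[C-]#[O+].[C-]#[O+].[C-]#[O+] | intermediate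
18 | (E)-1-[5-(benzyloxy)-2-hydroxy-4-methoxyphenyl]-3-methoxy-2-(3,4,5-trimethoxyphenyl)prop-2-en-1-one | CO/C=C(/C(=O)c1cc(OCc2ccccc2)c(OC)cc1O)c1cc(OC)c(OC)c(OC)c1 | intermediate
19 | 6-(benzyloxy)-7-methoxy-3-(3,4,5-trimethoxyphenyl)-4H-chromen-4-one | COc1cc2occ(-c3cc(OC)c(OC)c(OC)c3)c(=O)c2cc1OCc1ccccc1 | intermediate
20 | 6-hydroxy-7-methoxy-3-(3,4,5-trimethoxyphenyl)-4H-chromen-4-one | COc1cc2occ(-c3cc(OC)c(OC)c(OC)c3)c(=O)c2cc1O | target

Total step count: 9.
Longest linear sequence: 7 steps (steps 3–9, from 9 to 20). The carbene branch (steps 1–2) joins at step 7.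

Steps most likely to fail

Step 7.
- **Risk:** The electron-poor alkyne may insert slowly, so that thermal decay of the carbene complex competes. The acyl oxygen may capture the vinylcarbene or the ketene before the electrocyclisation. The ynone may oligomerise at chromium.
- **Fallback:** This route gives up the construction of ring A and buys it as a hydroquinone. It sets out from 9 and comes back at 20. Compound 9 is saponified (NaOH, MeOH–H2O) to 3,4,5-trimethoxyphenylacetic acid F1. F1 acylates commercial 2-methoxyhydroquinone in BF3·OEt2 at 80 °C, a Friedel–Crafts acylation para to the methoxy group and ortho to a hydroxyl. This gives the deoxybenzoin 1-(2,5-dihydroxy-4-methoxyphenyl)-2-(3,4,5-trimethoxyphenyl)ethan-1-one F2. A Vilsmeier-type one-carbon transfer with DMF and MeSO2Cl in the presence of BF3·OEt2 at 70 °C then adds C2 and closes ring C. It leads to 20 without any protecting group.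

Step 6.
- **Risk:** Addition to the hindered, push–pull amide may be slow. The acetylide may displace the β-methoxy group. The released amine may add to the terminal ynone during the quench.
- **Fallback:** This route replaces the organomagnesium addition by a catalytic acylation of an alkyne. It sets out from 12 and comes back at 16. Acid 12 is converted with (COCl)2 and catalytic DMF in CH2Cl2 into (E)-3-methoxy-2-(3,4,5-trimethoxyphenyl)acryloyl chloride F3. An acyl Sonogashira coupling with trimethylsilylacetylene (PdCl2(PPh3)2, CuI, Et3N, THF, rt) gives (E)-1-methoxy-2-(3,4,5-trimethoxyphenyl)-5-(trimethylsilyl)pent-1-en-4-yn-3-one F4. Protodesilylation with AcOH-buffered TBAF in THF at −20 °C gives 16, and no nucleophilic amine is ever present.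

Step 2.
- **Risk:** The acyloxycarbene may decay before alcoholysis. Benzyl alcohol may add to the vinyl terminus.
- **Fallback:** This route forms the O–CH2 bond instead of the carbene C–O bond. It sets out from 5 and comes back at 8. Salt 5 is O-alkylated directly with benzyl bromide under phase-transfer conditions (Bu4NBr, CH2Cl2–H2O, rt), a known SN2 alkylation of ammonium acylmetalates with reactive halides. It avoids both the acyloxycarbene and free alcohol, and it makes no compound outside the list (entry F0).

Further compounds
F1 | step 7 | 3,4,5-trimethoxyphenylacetic acid | OC(=O)Cc1cc(OC)c(OC)c(OC)c1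
F2 | step 7 | 1-(2,5-dihydroxy-4-methoxyphenyl)-2-(3,4,5-trimethoxyphenyl)ethan-1-one | COc1cc(O)c(cc1O)C(=O)Cc1cc(OC)c(OC)c(OC)c1
F3 | step 6 | (E)-3-methoxy-2-(3,4,5-trimethoxyphenyl)acryloyl chloride | CO/C=C(/C(=O)Cl)c1cc(OC)c(OC)c(OC)c1
F4 | step 6 | (E)-1-methoxy-2-(3,4,5-trimethoxyphenyl)-5-(trimethylsilyl)pent-1-en-4-yn-3-one | CO/C=C(/C(=O)C#C[Si](C)(C)C)c1cc(OC)c(OC)c(OC)c1
F0 | step 2 | none | none
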